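**Retrosynthetic overview**
1. Caraganin C ⇐ phenol deprotection and E-selective cross-metathesis (4-acetoxystyrene) of the all-trans 4-propenylchroman 19.
2. Pyran ring of 19 ⇐ ionic hydrogenation of the cyclic oxocarbenium from keto-phenol 17 ⇐ 2,4-dimethoxyphenyllithium + trans-dihydrocoumarin 14 (lactone of acid 12).
3. C3–C4 bond and both of its stereocentres ⇐ Ireland–Claisen [3,3] rearrangement of allylic ester 9 with 1,3-chirality transfer.
4. 9 ⇐ acid 8 + (S,E)-allylic alcohol 5 ⇐ Sonogashira coupling and Red-Al reduction from aryl iodide 2 and (S)-but-3-yn-2-ol 3.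
5. Ring order: all four benzene rings are bought; the only ring made is the O-heterocycle, closed as the lactone (step 7), opened (step 8) and reclosed as the pyran (step 9).

Assumption: (S)-but-3-yn-2-ol is bought as the single enantiomer (commercial, ≥98% ee) and is the only source of chirality; the target is (2R,3R,4R) as drawn.

**Route**

Step 1
Reactants: 1 2-iodo-5-methoxyphenol
Product: 2 1-iodo-4-methoxy-2-(methoxymethoxy)benzene
Conditions: MOMCl, i-Pr2NEt, CH2Cl2, 0 °C → rt
Reagents that add atoms: chloromethyl methyl ether (MOMCl), COCCl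
Why: O-alkylation of the phenol (Williamson-type acetal formation) masks the OH that would otherwise cyclise to a benzofuran in the Sonogashira step and be acylated in step 5.

Step 2
Reactants: 2 1-iodo-4-methoxy-2-(methoxymethoxy)benzene; 3 (S)-but-3-yn-2-ol
Product: 4 (S)-4-[4-methoxy-2-(methoxymethoxy)phenyl]but-3-yn-2-ol
Conditions: Pd(PPh3)2Cl2 (2 mol%), CuI (4 mol%), Et3N, THF, rt → 40 °C
Reagents that add atoms: none
Why: Sonogashira coupling of the aryl iodide with the terminal alkyne leaves the purchased carbinol stereocentre untouched.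

Step 3
Reactants: 4 (S)-4-[4-methoxy-2-(methoxymethoxy)phenyl]but-3-yn-2-ol
Product: 5 (S,E)-4-[4-methoxy-2-(methoxymethoxy)phenyl]but-3-en-2-ol
Conditions: Red-Al, THF, 0 °C → rt; aq. Rochelle salt; chromatography on Et3N-deactivated silica
Reagents that add atoms: none
Why: Alkoxide-directed trans-hydroalumination of the propargylic alcohol followed by protonolysis gives only the E-alkene and does not affect the (S)-carbinol.

Step 4
Reactants: 6 3-(4-hydroxyphenyl)propanoic acid
Product: 8 3-[4-(tert-butyldimethylsilyloxy)phenyl]propanoic acid, via bis-silylated silyl ester 7 (not isolated)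
Conditions: TBSCl (2.3 equiv), imidazole, DMF, rt; then AcOH/THF/H2O, rt
Reagents that add atoms: tert-butyldimethylsilyl chloride (TBSCl), CC(C)(C)[Si](C)(C)Cl
Why: Silylation of both OH groups followed by selective hydrolysis of the labile silyl ester leaves the phenol protected as a base-stable aryl silyl ether.

Step 5
Reactants: 5 (S,E)-4-[4-methoxy-2-(methoxymethoxy)phenyl]but-3-en-2-ol; 8 3-[4-(tert-butyldimethylsilyloxy)phenyl]propanoic acid
Product: 9 (S,E)-4-[4-methoxy-2-(methoxymethoxy)phenyl]but-3-en-2-yl 3-[4-(tert-butyldimethylsilyloxy)phenyl]propanoate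
Conditions: DCC, DMAP (cat.), CH2Cl2, 0 °C → rt
Reagents that add atoms: none
Why: Steglich esterification acylates the alcohol oxygen without touching the C–O stereocentre, so the (S) configuration is retained under neutral conditions that avoid ionisation of the electron-rich allylic system.

Step 6
Reactants: 9 (S,E)-4-[4-methoxy-2-(methoxymethoxy)phenyl]but-3-en-2-yl 3-[4-(tert-butyldimethylsilyloxy)phenyl]propanoate
Product: 12 (2R,3R,E)-2-[4-(tert-butyldimethylsilyloxy)benzyl]-3-[4-methoxy-2-(methoxymethoxy)phenyl]hex-4-enoic acid, via (E)-silyl ketene acetal 10 (not isolated), via trimethylsilyl ester 11 (not isolated)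
Conditions: LDA (1.2 equiv), TMSCl (internal quench), THF, −78 °C; then rt → 50 °C; 1 M HCl work-up
Reagents that add atoms: none
Why: Kinetic LDA/THF enolisation gives the (E)-silyl ketene acetal, which undergoes the Ireland–Claisen [3,3]-sigmatropic rearrangement through a chair transition state with the carbinol methyl pseudo-equatorial, so the (S)-C–O centre is transferred suprafacially into the new C2 (R) and C3 (R) centres (the future C3 and C4, trans in the ring) and the E-propenyl group.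

Step 7
Reactants: 12 (2R,3R,E)-2-[4-(tert-butyldimethylsilyloxy)benzyl]-3-[4-methoxy-2-(methoxymethoxy)phenyl]hex-4-enoic acid
Product: 14 (3R,4R)-3-[4-(tert-butyldimethylsilyloxy)benzyl]-7-methoxy-4-[(E)-prop-1-enyl]chroman-2-one, via phenol acid 13 (not isolated)
Conditions: TFA (10 equiv), CH2Cl2, 0 °C → rt
Reagents that add atoms: none
Why: Acidolysis of the MOM acetal frees the ortho phenol, which lactonises under the same acid catalysis to the trans-3,4-disubstituted dihydrocoumarin without touching either stereocentre (the aryl silyl ether survives TFA).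

Step 8
Reactants: 14 (3R,4R)-3-[4-(tert-butyldimethylsilyloxy)benzyl]-7-methoxy-4-[(E)-prop-1-enyl]chroman-2-one; 15 1-bromo-2,4-dimethoxybenzene
Product: 17 (2R,3R,E)-2-[4-(tert-butyldimethylsilyloxy)benzyl]-1-(2,4-dimethoxyphenyl)-3-(2-hydroxy-4-methoxyphenyl)hex-4-en-1-one, via 2,4-dimethoxyphenyllithium 16 (not isolated)
Conditions: 15, n-BuLi, THF, −78 °C; add to 14 (1.05 equiv ArLi), THF, −78 °C; AcOH quench at −78 °C
Reagents that add atoms: none
Why: Br/Li exchange gives the aryllithium, which opens the aryl-ester lactone by nucleophilic acyl substitution, and the hindered, electron-rich α-branched aryl ketone resists a second addition at −78 °C while the cold acidic quench protects the α-stereocentre.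

Step 9
Reactants: 17 (2R,3R,E)-2-[4-(tert-butyldimethylsilyloxy)benzyl]-1-(2,4-dimethoxyphenyl)-3-(2-hydroxy-4-methoxyphenyl)hex-4-en-1-one
Product: 19 (2R,3R,4R)-3-[4-(tert-butyldimethylsilyloxy)benzyl]-2-(2,4-dimethoxyphenyl)-7-methoxy-4-[(E)-prop-1-enyl]chroman, via oxocarbenium trifluoroacetate 18 (not isolated)
Conditions: Et3SiH (3 equiv), TFA (10 equiv), CH2Cl2, −40 → 0 °C
Reagents that add atoms: none
Why: The phenol closes onto the protonated ketone and water is lost to give the 2-aryl oxocarbenium, and in this ionic hydrogenation hydride adds axially, anti to the pseudo-axial C3–H of the half-chair that keeps the C3 and C4 groups pseudo-equatorial, so the C2 aryl ends equatorial and trans to the C3 benzyl (as in C-aryl glycoside lactol reductions).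

Step 10
Reactants: 19 (2R,3R,4R)-3-[4-(tert-butyldimethylsilyloxy)benzyl]-2-(2,4-dimethoxyphenyl)-7-methoxy-4-[(E)-prop-1-enyl]chroman; 20 4-vinylphenyl acetate (4-acetoxystyrene)
Product: 21 4-{(E)-2-[(2R,3R,4R)-3-[4-(tert-butyldimethylsilyloxy)benzyl]-2-(2,4-dimethoxyphenyl)-7-methoxychroman-4-yl]vinyl}phenyl acetate
Conditions: Hoveyda–Grubbs II (10 mol%), 20 (5 equiv), CH2Cl2, 40 °C, argon sweep
Reagents that add atoms: none
Why: Olefin cross-metathesis exchanges the methyl-capped alkene terminus for the styrene partner with loss of volatile propene and gives the conjugated E-styryl alkene under neutral conditions that leave the acid-labile 2-arylchroman and all stereocentres intact.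

Step 11
Reactants: 21 4-{(E)-2-[(2R,3R,4R)-3-[4-(tert-butyldimethylsilyloxy)benzyl]-2-(2,4-dimethoxyphenyl)-7-methoxychroman-4-yl]vinyl}phenyl acetate
Product: 22 caraganin C
Conditions: K2CO3, MeOH/THF, rt
Reagents that add atoms: none
Why: Base-mediated methanolysis cleaves both the aryl acetate and the phenolic silyl ether while the methyl ethers, the chroman and the stereocentres are inert to mild base.

**Compound list**
1 | 2-iodo-5-methoxyphenol | COc1ccc(I)c(O)c1 | starting material
2 | 1-iodo-4-methoxy-2-(methoxymethoxy)benzene | COCOc1cc(OC)ccc1I | intermediate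
3 | (S)-but-3-yn-2-ol | C[C@H](O)C#C | starting material
4 | (S)-4-[4-methoxy-2-(methoxymethoxy)phenyl]but-3-yn-2-ol | C[C@H](O)C#Cc1ccc(OC)cc1OCOC | intermediate
5 | (S,E)-4-[4-methoxy-2-(methoxymethoxy)phenyl]but-3-en-2-ol | C[C@H](O)/C=C/c1ccc(OC)cc1OCOC | intermediate
6 | 3-(4-hydroxyphenyl)propanoic acid | OC(=O)CCc1ccc(O)cc1 | starting material
7 | tert-butyldimethylsilyl 3-[4-(tert-butyldimethylsilyloxy)phenyl]propanoate | CC(C)(C)[Si](C)(C)OC(=O)CCc1ccc(O[Si](C)(C)C(C)(C)C)cc1 | intermediate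
8 | 3-[4-(tert-butyldimethylsilyloxy)phenyl]propanoic acid | OC(=O)CCc1ccc(O[Si](C)(C)C(C)(C)C)cc1 | intermediate
9 | (S,E)-4-[4-methoxy-2-(methoxymethoxy)phenyl]but-3-en-2-yl 3-[4-(tert-butyldimethylsilyloxy)phenyl]propanoate | C[C@H](OC(=O)CCc1ccc(O[Si](C)(C)C(C)(C)C)cc1)/C=C/c1ccc(OC)cc1OCOC | intermediate
10 | (E)-trimethylsilyl ketene acetal of 9 (CH2Ar cis to the allylic oxygen) | C[C@H](O/C(O[Si](C)(C)C)=C\Cc1ccc(O[Si](C)(C)C(C)(C)C)cc1)/C=C/c1ccc(OC)cc1OCOC | intermediate
11 | trimethylsilyl (2R,3R,E)-2-[4-(tert-butyldimethylsilyloxy)benzyl]-3-[4-methoxy-2-(methoxymethoxy)phenyl]hex-4-enoate | C[Si](C)(C)OC(=O)[C@H](Cc1ccc(O[Si](C)(C)C(C)(C)C)cc1)[C@@H](/C=C/C)c1ccc(OC)cc1OCOC | intermediate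
12 | (2R,3R,E)-2-[4-(tert-butyldimethylsilyloxy)benzyl]-3-[4-methoxy-2-(methoxymethoxy)phenyl]hex-4-enoic acid | OC(=O)[C@H](Cc1ccc(O[Si](C)(C)C(C)(C)C)cc1)[C@@H](/C=C/C)c1ccc(OC)cc1OCOC | intermediate
13 | (2R,3R,E)-2-[4-(tert-butyldimethylsilyloxy)benzyl]-3-(2-hydroxy-4-methoxyphenyl)hex-4-enoic acid | OC(=O)[C@H](Cc1ccc(O[Si](C)(C)C(C)(C)C)cc1)[C@@H](/C=C/C)c1ccc(OC)cc1O | intermediate
14 | (3R,4R)-3-[4-(tert-butyldimethylsilyloxy)benzyl]-7-methoxy-4-[(E)-prop-1-enyl]chroman-2-one | COc1ccc2c(c1)OC(=O)[C@H](Cc1ccc(O[Si](C)(C)C(C)(C)C)cc1)[C@H]2/C=C/C | intermediate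
15 | 1-bromo-2,4-dimethoxybenzene | COc1ccc(Br)c(OC)c1 | starting material
16 | 2,4-dimethoxyphenyllithium | [Li]c1ccc(OC)cc1OC | intermediate
17 | (2R,3R,E)-2-[4-(tert-butyldimethylsilyloxy)benzyl]-1-(2,4-dimethoxyphenyl)-3-(2-hydroxy-4-methoxyphenyl)hex-4-en-1-one | O=C(c1ccc(OC)cc1OC)[C@H](Cc1ccc(O[Si](C)(C)C(C)(C)C)cc1)[C@@H](/C=C/C)c1ccc(OC)cc1O | intermediate
18 | (3R,4R)-3-[4-(tert-butyldimethylsilyloxy)benzyl]-2-(2,4-dimethoxyphenyl)-7-methoxy-4-[(E)-prop-1-enyl]-3,4-dihydrochromenylium trifluoroacetate | COc1ccc2c(c1)[O+]=C(c1ccc(OC)cc1OC)[C@H](Cc1ccc(O[Si](C)(C)C(C)(C)C)cc1)[C@H]2/C=C/C.[O-]C(=O)C(F)(F)F | intermediate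
19 | (2R,3R,4R)-3-[4-(tert-butyldimethylsilyloxy)benzyl]-2-(2,4-dimethoxyphenyl)-7-methoxy-4-[(E)-prop-1-enyl]chroman | COc1ccc2c(c1)O[C@@H](c1ccc(OC)cc1OC)[C@H](Cc1ccc(O[Si](C)(C)C(C)(C)C)cc1)[C@H]2/C=C/C | intermediate
20 | 4-vinylphenyl acetate (4-acetoxystyrene) | C=Cc1ccc(OC(C)=O)cc1 | starting material
21 | 4-{(E)-2-[(2R,3R,4R)-3-[4-(tert-butyldimethylsilyloxy)benzyl]-2-(2,4-dimethoxyphenyl)-7-methoxychroman-4-yl]vinyl}phenyl acetate | COc1ccc2c(c1)O[C@@H](c1ccc(OC)cc1OC)[C@H](Cc1ccc(O[Si](C)(C)C(C)(C)C)cc1)[C@H]2/C=C/c1ccc(OC(C)=O)cc1 | intermediate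
22 | caraganin C, (2R,3R,4R) | COc1ccc2c(c1)O[C@@H](c1ccc(OC)cc1OC)[C@H](Cc1ccc(O)cc1)[C@H]2/C=C/c1ccc(O)cc1 | target

**Step count**
Total: 11 steps. Longest linear sequence: 10 steps (1, 2, 3, 5, 6, 7, 8, 9, 10, 11); step 4 is a one-step side branch.

**Three steps most likely to fail**

Step 8 (double addition of the aryllithium, or enolisation of the lactone instead of addition). The fallback sets out from acid 12 and comes back at chroman 19. Acid 12 is coupled with N,O-dimethylhydroxylamine hydrochloride (EDC·HCl, HOBt, i-Pr2NEt, CH2Cl2) to give the MOM-protected Weinreb amide F1. Its chelated tetrahedral adduct with aryllithium 16 (THF, −78 → 0 °C) cannot over-add and releases, on quench, the MOM-protected aryl ketone F2. Treating F2 with TFA in CH2Cl2 (MOM cleavage and ring closure to the oxocarbenium) followed by Et3SiH then gives 19, so lactone 14 and keto-phenol 17 are bypassed.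

Step 9 (hydride attack through the diaxial half-chair would give the 2,3-cis epimer, and the electron-rich benzylic C2–O bond can be over-reduced by the silane). The fallback sets out from keto-phenol 17 and comes back at chroman 19. NaBH4 in MeOH at 0 °C reduces 17 to the benzylic alcohol, (2R,3R,E)-2-[4-(tert-butyldimethylsilyloxy)benzyl]-1-(2,4-dimethoxyphenyl)-3-(2-hydroxy-4-methoxyphenyl)hex-4-en-1-ol F3, whose carbinol configuration does not matter. Catalytic PPTS or CSA in CH2Cl2 at rt then ionises F3 to the 2,4-dimethoxybenzylic cation, which the phenol traps reversibly in an SN1 cyclodehydration. With no hydride source present this converges on the all-equatorial 2,3-trans-3,4-trans chroman 19.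

Step 10 (cross-metathesis at a propenyl group next to a hindered, doubly substituted allylic carbon, with styrene homodimerisation competing). The fallback sets out from chroman 19 and comes back at target 22. Lemieux–Johnson cleavage (cat. OsO4, NMO, acetone/H2O; then NaIO4) converts the propenyl group of 19 into the aldehyde, (2R,3R,4R)-3-[4-(tert-butyldimethylsilyloxy)benzyl]-2-(2,4-dimethoxyphenyl)-7-methoxychroman-4-carbaldehyde F4. Horner–Wadsworth–Emmons olefination of F4 with diethyl [4-(tert-butyldimethylsilyloxy)benzyl]phosphonate and KOtBu (THF, 0 °C) gives the E-configured bis-silyl ether F5; any base epimerisation at C4 favours the desired trans arrangement. K2CO3 in MeOH then removes both silyl groups to give 22.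

**Further compounds**
F1 | step 8 | (2R,3R,E)-2-[4-(tert-butyldimethylsilyloxy)benzyl]-N-methoxy-3-[4-methoxy-2-(methoxymethoxy)phenyl]-N-methylhex-4-enamide | CON(C)C(=O)[C@H](Cc1ccc(O[Si](C)(C)C(C)(C)C)cc1)[C@@H](/C=C/C)c1ccc(OC)cc1OCOC
F2 | step 8 | (2R,3R,E)-2-[4-(tert-butyldimethylsilyloxy)benzyl]-1-(2,4-dimethoxyphenyl)-3-[4-methoxy-2-(methoxymethoxy)phenyl]hex-4-en-1-one | O=C(c1ccc(OC)cc1OC)[C@H](Cc1ccc(O[Si](C)(C)C(C)(C)C)cc1)[C@@H](/C=C/C)c1ccc(OC)cc1OCOC
F3 | step 9 | (2R,3R,E)-2-[4-(tert-butyldimethylsilyloxy)benzyl]-1-(2,4-dimethoxyphenyl)-3-(2-hydroxy-4-methoxyphenyl)hex-4-en-1-ol (C1 epimers) | OC(c1ccc(OC)cc1OC)[C@H](Cc1ccc(O[Si](C)(C)C(C)(C)C)cc1)[C@@H](/C=C/C)c1ccc(OC)cc1O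
F4 | step 10 | (2R,3R,4R)-3-[4-(tert-butyldimethylsilyloxy)benzyl]-2-(2,4-dimethoxyphenyl)-7-methoxychroman-4-carbaldehyde | COc1ccc2c(c1)O[C@@H](c1ccc(OC)cc1OC)[C@H](Cc1ccc(O[Si](C)(C)C(C)(C)C)cc1)[C@H]2C=O
F5 | step 10 | tert-butyl{4-[(E)-2-((2R,3R,4R)-3-[4-(tert-butyldimethylsilyloxy)benzyl]-2-(2,4-dimethoxyphenyl)-7-methoxychroman-4-yl)vinyl]phenoxy}dimethylsilane | COc1ccc2c(c1)O[C@@H](c1ccc(OC)cc1OC)[C@H](Cc1ccc(O[Si](C)(C)C(C)(C)C)cc1)[C@H]2/C=C/c1ccc(O[Si](C)(C)C(C)(C)C)cc1
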